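## Retrosynthetic overview
1. The (2S)-flavanone C-ring is closed last, by an enantioselective oxa-Michael cyclisation of a 2'-hydroxychalcone, followed by global MOM removal.
2. The chalcone comes from a Claisen–Schmidt condensation of a 3'-lavandulyl-4',6'-bis-MOM-2'-hydroxyacetophenone with 2,4-bis-MOM-benzaldehyde. The 6'-O-MOM blocks the wrong (6-lavandulyl) ring closure.
3. The lavandulyl acetophenone comes from reductive Friedel–Crafts alkylation of phloroacetophenone (symmetric, so no regiochemistry issue) with the chiral acetal (MeO)2CH–CH(isopropenyl)–CH2CH=CMe2.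
4. That acetal comes from Wittig isopropylidenation of a β-isopropenyl aldehyde. The aldehyde is made by organocatalytic iminium β-alkenylation of fumaraldehyde mono(dimethyl acetal), which sets the first stereocentre.

**Assumptions**
- The target is natural (−)-sophoraflavanone G. From the SMILES, C2 is S and the lavandulyl CH is R.
- The (2R,5R)-imidazolidinone directs the alkenyl group to the iminium face anti to its benzyl group. This is the face that is Si for a β-alkyl iminium and Re here, because the acetal carbon outranks Cα. It gives the (S)-aldehyde 4 and therefore the R-lavandulyl centre. If the opposite enantiomer formed, the (2S,5S) catalyst would be used.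
- The iminophosphorane 15 is used as the enantiomer that delivers the (2S)-flavanone.
- Catalysts 3 and 15 are treated as prepared reagents, listed as starting materials. 3 is commercial. 15 is made separately from tert-leucine-derived 1,2-diamine by thiourea formation at the primary amine with 3,5-bis(trifluoromethyl)phenyl isothiocyanate, then iminophosphorane formation with tris(4-methoxyphenyl)phosphine dibromide/Et3N. These catalyst preparations are not counted in the substrate route.

## Route

**Step 1**
Reactants: 1 (E)-4,4-dimethoxybut-2-enal (fumaraldehyde mono(dimethyl acetal)); 2 potassium isopropenyltrifluoroborate; 3 (2R,5R)-5-benzyl-2-tert-butyl-3-methylimidazolidin-4-one·TFA (catalyst)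
Product: 4 (S)-4,4-dimethoxy-3-(prop-1-en-2-yl)butanal
Conditions: 3 (20 mol%), 2 (1.5 equiv), CH2Cl2/i-PrOH 9:1, −10 °C, 36 h; aq. NaHCO3 work-up
Reagents that add atoms: 2, potassium isopropenyltrifluoroborate, C=C(C)[B-](F)(F)F.[K+] (adds the isopropenyl group)
Why: Iminium-catalysed asymmetric conjugate alkenylation (organotrifluoroborate addition to an enal). The E-iminium of 1 has one face shielded by the catalyst's benzyl group, so the alkenyl-BF3K adds to the β-carbon on the open face and sets the first stereocentre (S). This centre is β to the carbonyl, so it cannot epimerise by enolisation.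

**Step 2**
Reactants: 4; 5 isopropyltriphenylphosphonium iodide
Product: 6 (S)-1,1-dimethoxy-5-methyl-2-(prop-1-en-2-yl)hex-4-ene
Conditions: 5, KOt-Bu, THF, 0 °C → rt
Reagents that add atoms: 5, CC(C)[P+](c1ccccc1)(c1ccccc1)c1ccccc1.[I-] (adds =CMe2)
Why: Wittig olefination converts CH2CHO into the prenyl group CH2CH=CMe2. The stereocentre is not α to the aldehyde and is untouched, and the dimethyl acetal is stable to the basic ylide.

**Step 3**
Reactants: 6; 7 2,4,6-trihydroxyacetophenone (phloroacetophenone); 8 Hantzsch ester (diethyl 2,6-dimethyl-1,4-dihydropyridine-3,5-dicarboxylate)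
Product: 9 (R)-1-[2,4,6-trihydroxy-3-(2-isopropenyl-5-methylhex-4-enyl)phenyl]ethanone (3'-lavandulylphloroacetophenone)
Conditions: 7 (3 equiv), 6, Sc(OTf)3 (10 mol%), MeCN, 0 °C, 2 h; then 8 (1.5 equiv), 40 °C
Reagents that add atoms: none (8 only delivers H2)
Why: Lewis-acid Friedel–Crafts hydroxyalkylation of the oxocarbenium ion from 6 at the symmetric phloroglucinol carbon. Loss of MeOH gives an o-quinone methide, which the Hantzsch ester reduces by conjugate hydride transfer (reductive Friedel–Crafts alkylation). Excess 7 suppresses dialkylation. The stereocentre is retained (its descriptor changes from S to R only because the CIP priorities change), because trapping by the phenol outcompetes enol-ether formation.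

**Step 4**
Reactants: 9; 10 chloromethyl methyl ether (MOMCl)
Product: 11 (R)-1-[2-hydroxy-4,6-bis(methoxymethoxy)-3-lavandulylphenyl]ethanone
Conditions: 10 (2.1 equiv), K2CO3, acetone, 0 °C → rt
Reagents that add atoms: 10, MOMCl, ClCOC (adds two CH2OCH3 groups)
Why: Williamson-type MOM etherification. The non-chelated, most acidic 4'-OH reacts first. Of the two chelated OH groups, the 6'-OH is unhindered, whereas the 2'-OH is flanked by the lavandulyl group and the acetyl and reacts slowest, so it stays free for ring closure on the C-8 side.

**Step 5**
Reactants: 12 2,4-dihydroxybenzaldehyde; 10 MOMCl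
Product: 13 2,4-bis(methoxymethoxy)benzaldehyde
Conditions: NaH (2.2 equiv), DMF, 0 °C; then 10 (2.2 equiv), 0 °C → rt
Reagents that add atoms: 10, MOMCl, ClCOC
Why: Double phenol MOM protection, so the B-ring survives base-mediated condensation and can be unmasked later.

**Step 6**
Reactants: 11; 13
Product: 14 (E)-chalcone, 2'-hydroxy-3'-lavandulyl-4',6'-bis-MOM with a 2,4-bis-MOM B-ring
Conditions: 50% aq. KOH, EtOH, rt, 48 h; quench with AcOH at 0 °C
Reagents that add atoms: none
Why: Claisen–Schmidt condensation. The 2'-phenolate persists under basic conditions, and the acidic quench at low temperature avoids racemic cyclisation.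

**Step 7**
Reactants: 14; 15 bifunctional iminophosphorane (BIMP-type) catalyst, tert-leucine-derived thiourea
Product: 16 (2S)-8-lavandulyl-5,7,2',4'-tetrakis(MOM-oxy)flavanone
Conditions: 15 (10 mol%, enantiomer giving the (2S) product), toluene (0.02 M), −20 °C, 48 h
Reagents that add atoms: none (isomerisation)
Why: Proposed new method: the strongly basic iminophosphorane deprotonates the chelated, hindered 2'-OH, giving a chiral aminophosphonium phenoxide ion pair, while the thiourea N–H groups bind the enone C=O and hold the E-enone s-cis. 6-endo oxa-Michael closure then occurs on one enone face, and the aminophosphonium protonates the enolate at C3 to set C2 (S). The closest known reactions are cinchona-thiourea oxa-Michael cyclisations of simple 2'-hydroxychalcones and BIMP-catalysed intramolecular oxa-Michael additions to unsaturated esters and amides. The new feature is the very electron-rich, ortho-branched enone, whose 6'-O-MOM, B-ring 2,4-dialkoxy groups and 2'-OH flanked by a branched alkyl group have not been tested. Low temperature and stopping at full conversion limit retro-Michael racemisation.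

**Step 8**
Reactants: 16
Product: 17 sophoraflavanone G, (2S)-5,7,2',4'-tetrahydroxy-8-[(2R)-2-isopropenyl-5-methylhex-4-enyl]flavanone
Conditions: 2 M aq. HCl, MeOH/THF 1:1, 40 °C, 8 h (monitor by LC-MS)
Reagents that add atoms: none (only H is added)
Why: Acid-catalysed MOM acetal hydrolysis. Flavanone C2 and the lavandulyl centre are not epimerisable under acid. The prenyl and isopropenyl alkenes tolerate moderately dilute aqueous HCl at 40 °C, and stopping at full conversion limits cyclisation of the isopropenyl group onto the 7-OH. This matches the target SMILES: C2 is S, the lavandulyl CH is R, and the substituents are 5,7,2',4'-OH and 8-lavandulyl.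

## Compound list
1 | (E)-4,4-dimethoxybut-2-enal | COC(OC)/C=C/C=O | starting material
2 | potassium isopropenyltrifluoroborate | C=C(C)[B-](F)(F)F.[K+] | starting material
3 | (2R,5R)-5-benzyl-2-tert-butyl-3-methylimidazolidin-4-one·TFA (catalyst) | CN1[C@H](C(C)(C)C)N[C@H](Cc2ccccc2)C1=O.OC(=O)C(F)(F)F | starting material
4 | (S)-4,4-dimethoxy-3-(prop-1-en-2-yl)butanal | O=CC[C@@H](C(C)=C)C(OC)OC | intermediate
5 | isopropyltriphenylphosphonium iodide | CC(C)[P+](c1ccccc1)(c1ccccc1)c1ccccc1.[I-] | starting material
6 | (S)-1,1-dimethoxy-5-methyl-2-(prop-1-en-2-yl)hex-4-ene | CC(C)=CC[C@@H](C(C)=C)C(OC)OC | intermediate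
7 | 2,4,6-trihydroxyacetophenone | CC(=O)c1c(O)cc(O)cc1O | starting material
8 | Hantzsch ester | CCOC(=O)C1=C(C)NC(C)=C(C1)C(=O)OCC | starting material
9 | (R)-3'-lavandulyl-2',4',6'-trihydroxyacetophenone | C=C(C)[C@H](CC=C(C)C)Cc1c(O)cc(O)c(C(C)=O)c1O | intermediate
10 | chloromethyl methyl ether (MOMCl) | ClCOC | starting material
11 | (R)-3'-lavandulyl-2'-hydroxy-4',6'-bis(MOM-oxy)acetophenone | C=C(C)[C@H](CC=C(C)C)Cc1c(OCOC)cc(OCOC)c(C(C)=O)c1O | intermediate
12 | 2,4-dihydroxybenzaldehyde | O=Cc1ccc(O)cc1O | starting material
13 | 2,4-bis(methoxymethoxy)benzaldehyde | O=Cc1ccc(OCOC)cc1OCOC | intermediate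
14 | MOM-protected (R)-3'-lavandulyl-2'-hydroxychalcone | C=C(C)[C@H](CC=C(C)C)Cc1c(OCOC)cc(OCOC)c(C(=O)/C=C/c2ccc(OCOC)cc2OCOC)c1O | intermediate
15 | tert-leucine-derived thiourea iminophosphorane catalyst (prepared catalyst; one enantiomer, stereochemistry not shown) | CC(C)(C)C(CNC(=S)Nc1cc(C(F)(F)F)cc(C(F)(F)F)c1)N=P(c1ccc(OC)cc1)(c1ccc(OC)cc1)c1ccc(OC)cc1 | starting material
16 | (2S)-8-lavandulyl-5,7,2',4'-tetrakis(MOM-oxy)flavanone | C=C(C)[C@H](CC=C(C)C)Cc1c(OCOC)cc(OCOC)c2c1O[C@H](c1ccc(OCOC)cc1OCOC)CC2=O | intermediate
17 | sophoraflavanone G | C=C(C)[C@H](CC=C(C)C)Cc1c(O)cc(O)c2c1O[C@H](c1ccc(O)cc1O)CC2=O | target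

**Total steps:** 8, including the one-step preparation of aldehyde 13 and excluding the separate preparation of catalyst 15.
**Longest linear sequence:** 7 steps (1 → 4 → 6 → 9 → 11 → 14 → 16 → 17).

## Three steps most likely to fail
1. **Step 7 (proposed new step).** The hindered, electron-rich, chelated chalcone may cyclise slowly, reversibly or with low ee. The chalcone/flavanone equilibrium may also lie on the chalcone side.
   - Fallback (known chemistry): cyclise 14 racemically (NaOAc, EtOH, 80 °C) and isolate (2S)-16 by preparative chiral-stationary-phase HPLC.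
2. **Step 3.** Risks are epimerisation through the oxocarbenium ion, acid-promoted cyclisation of the alkenes, and dialkylation.
   - Fallback: mild acetal hydrolysis and immediate Luche reduction to (S)-lavandulol, conversion to the bromide (CBr4, PPh3), then C-alkylation of 7 under basic conditions. This replaces the cationic Friedel–Crafts pathway with SN2 alkylation.
3. **Step 4.** Non-selective MOM protection could give the 2'-OMOM/6'-OH isomer, which would cyclise to the 6-lavandulyl flavanone.
   - Fallback: reorder the steps. Make 2'-hydroxy-4',6'-bis(MOM)acetophenone from 7 first (unambiguous by symmetry), then perform the reductive Friedel–Crafts of 6 at C-3, guided by the ortho free OH through o-quinone methide formation.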